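Readings and results were computed for substances that don't exist; the scatter is artificial.

In a one-step world J and Z make X and nothing goes back, so X climbs while both are there. The earlier runs show something else.

| flask | J | Z | remark | time |
|---|---|---|---|---|
| Thursday's | 0.034 M | 3 equiv (fed, over 4.0 min) | run made earlier |  |
| Saturday's | 0.075 M | 3 equiv (fed, over 4.0 min) | run made earlier |  |
| larch | 0.050 M | 3.00 equiv (fed, over 4.0 min) |  | 40 min |
| cedar | 0.050 M | 3.00 equiv (fed, over 12 min) |  | 40 min |
| birch | 0.050 M | 3.00 equiv (fed, over 40 min) |  | 40 min |

- Thursday's (time / min: X / %): 4.00: 10.3; 8.00: 20.1; 12.0: 19.9; 15.0: 19.5; 20.0: 17.1; 25.0: 20.1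
- Saturday's (time / min: X / %): 4.00: 9.1; 8.00: 18.5; 12.0: 21.8; 15.0: 23.4; 20.0: 21.6; 25.0: 22.0

(scatter of a reading: 1 percentage point)

- J is a solid; its amount is given per volume of the solution
- at the start none of J is in solution
- "hardly changes" means that all values lie within two and a half points (for a concentration: within two and a half percent of the largest)

1. amount of X at the end, in percent of the J charged for larch, cedar, birch, in this order
2. the shape of the row from first to last (rises all the way / hardly changes / falls, then rises / rises, then falls / falls all the way)

Compare Thursday's run with Saturday's. Saturday's carries twice the J, with Z in the same proportion, yet the readings of both runs stop rising at nearly the same percent of the J charged. From 12.0 min on, Thursday's readings average 19.1% and Saturday's 22.2%. If each X holds one Z, such a stop has used about 6.37% to 7.40% of the Z charged, so lack of Z does not explain it. I read the stop as a balance, an equilibrium limit: X forms and goes back at equal speed. That reading also fits Saturday's plateau standing higher, since more of both partners pushes a balance forward, and the gap is larger than the 1 percentage point scatter of a single reading.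

So you can carry one quantity: the ceiling, the percent of the J charged at which X levels off in these readings once the whole Z is in. Placing the loading of larch, cedar and birch between the two runs gives 20.3%.

At the speed of the early rise, read at 4.00 min, I estimate that X needs about 8.39 min to reach the ceiling. The feed of larch is shorter than that, while those of cedar and birch are longer , but the asked time of 40 min is longer than the climb and the feed of birch lasts up to it, so I expect X to reach the ceiling by the end in larch, cedar and birch alike. A balance asks what is in the flask, not how it came there, so my reckoning puts larch, cedar and birch near the ceiling and calls the shape of the row hardly changes.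

The forecast differs from mine: it gives 21%, 31% and 45%, rises all the way, holding that “Z must be dying on its own”. The flask gives 21.1%, 21.7% and 21.9%, so the row hardly changes.

    J ⇌ D, rate k1*(cs1 - [D]) while solid is left; crystals form when [D] > cs1 (solubility = 32.0 mM, k = 0.0174 /s)
    J + X → G (k = 0.00733 /M/s)
    D + Z ⇌ X (K = 3.02 /M, k = 0.0126 /M/s)
    D + X → E (k = 0.00829 /M/s)

Here D is J in solution. Larch ends 0.80 points above the ceiling, and birch, with a feed ten times as long, ends 1.6 points above it. The main reason birch ends so low is the back step, X to D and Z: with that step taken away, birch ends at 62.5% against 21.9%.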